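**Retrosynthetic overview**

1. Feature: C3 and C3'' are bonded to each other, each carries a ketone carbon (C4, C4'') and each lies next to an O-bearing benzylic carbon (C2, C2''), so C4–C3–C3''–C4'' is a 2,3-disubstituted succinyl unit between two carbinol carbons. All four stereocentres are S and both pyranone rings are 2,3-cis.
2. Key disconnection: C3–C4 and C3''–C4'' are made together by syn addition of two CO-derived ester carbons across the C3=C3'' bond of the (1S,4S,E)-enediol bis-silyl ether 7; C2 and C2'' choose the face.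
3. Before: the C3=C3'' alkene comes from a Wittig reaction (enedione 5), and C2/C2'' from a double Corey–Bakshi–Shibata reduction.
4. After: the diester is locked as cis-fused bislactone 12; an o-fluoroaryllithium adds to each lactone carbonyl (C4–C4a, C4''–C4a''); two SNAr closures (O1–C8a, O1''–C8a'') follow; hydrogenolysis is last.
5. Ring order: the B-ring aryls are present from the start; two temporary γ-lactones (step 6), then the two A rings attached (step 9), then both pyranone rings in one operation (step 10).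

Key step: step 5

Assumption: in the reduction of 5 the aryl ring is taken as the large carbonyl substituent, as in aryl alkyl ketones, so the (R)-oxazaborolidine is expected to give the (S)-carbinols; if the sense proves opposite, the (S)-catalyst is used.

**Route**

Step 1
Reactants: 1 1-[4-(benzyloxy)phenyl]-2-bromoethan-1-one
Product: 3 1-[4-(benzyloxy)phenyl]-2-(triphenylphosphoranylidene)ethan-1-one, via phosphonium bromide 2 (not isolated)
Conditions: PPh3, PhMe, rt; then 2 M aq. NaOH, CH2Cl2, rt
Reagents that add atoms: triphenylphosphine, c1ccc(cc1)P(c1ccccc1)c1ccccc1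
Why: SN2 quaternisation of the phosphine by the α-bromoketone and deprotonation of the salt should give the acyl-stabilised ylide (Wittig reagent preparation).

Step 2
Reactants: 3 1-[4-(benzyloxy)phenyl]-2-(triphenylphosphoranylidene)ethan-1-one; 4 4-methoxyphenylglyoxal monohydrate
Product: 5 (E)-1-[4-(benzyloxy)phenyl]-4-(4-methoxyphenyl)but-2-ene-1,4-dione
Conditions: CH2Cl2, 4 Å molecular sieves, rt
Reagents that add atoms: none
Why: Wittig olefination of the aldehyde carbon of the glyoxal by the stabilised ylide should be E-selective and leave the less electrophilic aryl ketone untouched.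

Step 3
Reactants: 5 (E)-1-[4-(benzyloxy)phenyl]-4-(4-methoxyphenyl)but-2-ene-1,4-dione
Product: 6 (1S,4S,E)-1-[4-(benzyloxy)phenyl]-4-(4-methoxyphenyl)but-2-ene-1,4-diol
Conditions: (R)-2-methyl-CBS-oxazaborolidine (40 mol%), catecholborane (3 equiv), PhMe/CH2Cl2, −78 °C; MeOH, then aq. NaHCO3
Reagents that add atoms: none
Why: Corey–Bakshi–Shibata reduction of both aryl ketones, in which the catalyst sets each carbinol as S by hydride delivery to the face defined by the aryl group as the large substituent; the low temperature favours 1,2- over 1,4-reduction, the second reduction statistically enriches the (S,S) isomer over its enantiomer, and the minor unlike diol is removed by chromatography or crystallisation.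

Step 4
Reactants: 6 (1S,4S,E)-1-[4-(benzyloxy)phenyl]-4-(4-methoxyphenyl)but-2-ene-1,4-diol
Product: 7 (1S,4S,E)-1-[4-(benzyloxy)phenyl]-1,4-bis(tert-butyldimethylsilyloxy)-4-(4-methoxyphenyl)but-2-ene
Conditions: TBSCl (2.5 equiv), imidazole, DMF, rt
Reagents that add atoms: tert-butyldimethylsilyl chloride, CC(C)(C)[Si](C)(C)Cl
Why: silylation of the two secondary alcohols under basic, non-ionising conditions should leave the acid-sensitive benzylic allylic C–O bonds and both stereocentres untouched.

Step 5
Reactants: 7 (1S,4S,E)-1-[4-(benzyloxy)phenyl]-1,4-bis(tert-butyldimethylsilyloxy)-4-(4-methoxyphenyl)but-2-ene; 8 carbon monoxide; 9 methanol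
Product: 10 dimethyl (2S,3S)-2-[(S)-[4-(benzyloxy)phenyl](tert-butyldimethylsilyloxy)methyl]-3-[(S)-(tert-butyldimethylsilyloxy)(4-methoxyphenyl)methyl]butanedioate
Conditions: Pd(OCOCF3)2 (5 mol%), N,N'-bis(2,6-dimethylphenyl)butane-2,3-diimine (5.5 mol%), p-benzoquinone (1.5 equiv), TsOH·H2O (2 mol%), CO (4 bar), MeOH/THF 7:1, 20 °C
Reagents that add atoms: carbon monoxide 8, [C-]#[O+]; methanol 9, CO
Why: This is the palladium-catalysed oxidative bis(alkoxycarbonylation) of a 1,2-disubstituted alkene: methanol attacks CO bound to divalent palladium to give a Pd–CO2Me unit, the alkene inserts syn into that Pd–C bond, CO inserts into the new alkyl–Pd bond with retention, and methanolysis of the acyl releases the diester and zerovalent palladium, which benzoquinone returns to the divalent state. No ring is closed; the two new bonds are C3–C4 and C3''–C4''. Because both ester carbons arrive on one face of an E alkene, C3 and C3'' must come out like (S,S or R,R), which the mechanism fixes. The face is chosen by C2 and C2'': they are related by the twofold axis through the alkene midpoint, so both bias the same face, and in the rotamer with each silyloxy group near the alkene plane and each aryl group perpendicular to it the palladium acyl should add anti to both aryl groups (the face anti to both C–O bonds when the allylic hydrogens are eclipsed), giving the 2,3-syn and 2'',3''-syn array, i.e. (2S,3S,3''S,2''S). The step needs high facial selectivity, which this matched double bias is expected to supply, and CO insertion faster than β-hydride or β-silyloxy elimination from the alkylpalladium, which CO pressure, the chelating diimine and coordination of the first ester carbonyl favour.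

Step 6
Reactants: 10 dimethyl (2S,3S)-2-[(S)-[4-(benzyloxy)phenyl](tert-butyldimethylsilyloxy)methyl]-3-[(S)-(tert-butyldimethylsilyloxy)(4-methoxyphenyl)methyl]butanedioate
Product: 12 (3S,3aS,6S,6aS)-6-[4-(benzyloxy)phenyl]-3-(4-methoxyphenyl)tetrahydro-1H,4H-furo[3,4-c]furan-1,4-dione, via dihydroxy diester 11 (not isolated)
Conditions: TBAF (3 equiv), AcOH (3 equiv), THF, 0 °C to rt; then PPTS (cat.), PhMe, 50 °C
Reagents that add atoms: none
Why: fluoride desilylation followed by lactonisation of each freed hydroxyl onto its γ ester (C2–OH onto C4'', C2''–OH onto C4); the like C3/C3'' configuration allows only the cis-fused bicycle with both aryl groups on the convex face, and no stereocentre is touched.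

Step 7
Reactants: 13 5-fluorobenzene-1,3-diol
Product: 14 1,3-bis(benzyloxy)-5-fluorobenzene
Conditions: BnBr (2.2 equiv), K2CO3, DMF, 60 °C
Reagents that add atoms: benzyl bromide, BrCc1ccccc1
Why: Williamson etherification of both phenols.

Step 8
Reactants: 14 1,3-bis(benzyloxy)-5-fluorobenzene
Product: 15 1,5-bis(benzyloxy)-2-bromo-3-fluorobenzene
Conditions: NBS (1.0 equiv), MeCN, 0 °C
Reagents that add atoms: N-bromosuccinimide, O=C1CCC(=O)N1Br
Why: electrophilic aromatic bromination para to one benzyloxy group and ortho to the other should prefer the position next to fluorine, which is less hindered than the one between the two benzyloxy groups.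

Step 9
Reactants: 12 (3S,3aS,6S,6aS)-6-[4-(benzyloxy)phenyl]-3-(4-methoxyphenyl)tetrahydro-1H,4H-furo[3,4-c]furan-1,4-dione; 15 1,5-bis(benzyloxy)-2-bromo-3-fluorobenzene
Product: 17 (2S,3S)-1,4-bis[2,4-bis(benzyloxy)-6-fluorophenyl]-2-[(S)-[4-(benzyloxy)phenyl](hydroxy)methyl]-3-[(S)-hydroxy(4-methoxyphenyl)methyl]butane-1,4-dione, via aryllithium 16 (not isolated)
Conditions: 15 (2.6 equiv), n-BuLi (2.5 equiv), THF, −78 °C, 15 min; add 12, −78 °C; AcOH, −78 °C
Reagents that add atoms: none
Why: bromine–lithium exchange gives an o-fluoroaryllithium that is stable to LiF loss at −78 °C and should add once to each lactone carbonyl (nucleophilic acyl addition that stops at the lithium hemiketal), so the cold acidic quench releases two aryl ketones and the C2/C2'' hydroxyls with all four stereocentres unchanged (17 is in ring–chain equilibrium with its bis-hemiketal).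

Step 10
Reactants: 17 (2S,3S)-1,4-bis[2,4-bis(benzyloxy)-6-fluorophenyl]-2-[(S)-[4-(benzyloxy)phenyl](hydroxy)methyl]-3-[(S)-hydroxy(4-methoxyphenyl)methyl]butane-1,4-dione
Product: 18 (2S,2'S,3S,3'S)-5,5',7,7'-tetrakis(benzyloxy)-2-[4-(benzyloxy)phenyl]-2'-(4-methoxyphenyl)-[3,3'-bichromane]-4,4'-dione
Conditions: KN(SiMe3)2 (2.05 equiv), THF, −78 to −20 °C; AcOH
Reagents that add atoms: none
Why: double intramolecular SNAr, in which each alkoxide attacks the fluorine-bearing carbon ortho to its β ketone to form a six-membered ring (O1–C8a, O1''–C8a'') in preference to the seven-membered alternative; the C2–O and C2''–O bonds are not broken, so configuration is retained, and cold stoichiometric base is chosen to limit retro-aldol cleavage and C3 epimerisation.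

Step 11
Reactants: 18 (2S,2'S,3S,3'S)-5,5',7,7'-tetrakis(benzyloxy)-2-[4-(benzyloxy)phenyl]-2'-(4-methoxyphenyl)-[3,3'-bichromane]-4,4'-dione
Product: 19 sikokianin A
Conditions: H2 (1 atm), 10% Pd/C, EtOAc/MeOH, rt
Reagents that add atoms: none
Why: hydrogenolysis of the five benzyl ethers under neutral conditions should leave the methyl ether, the ketones and the base-sensitive 2,3-cis centres intact.

**Compound list**

1 | 1-[4-(benzyloxy)phenyl]-2-bromoethan-1-one | BrCC(=O)c1ccc(OCc2ccccc2)cc1 | starting material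
2 | [2-(4-benzyloxyphenyl)-2-oxoethyl]triphenylphosphonium bromide | [Br-].O=C(C[P+](c1ccccc1)(c1ccccc1)c1ccccc1)c1ccc(OCc2ccccc2)cc1 | intermediate
3 | 1-[4-(benzyloxy)phenyl]-2-(triphenylphosphoranylidene)ethan-1-one | O=C(C=P(c1ccccc1)(c1ccccc1)c1ccccc1)c1ccc(OCc2ccccc2)cc1 | intermediate
4 | 4-methoxyphenylglyoxal monohydrate | COc1ccc(cc1)C(=O)C(O)O | starting material
5 | (E)-1-[4-(benzyloxy)phenyl]-4-(4-methoxyphenyl)but-2-ene-1,4-dione | COc1ccc(cc1)C(=O)/C=C/C(=O)c1ccc(OCc2ccccc2)cc1 | intermediate
6 | (1S,4S,E)-1-[4-(benzyloxy)phenyl]-4-(4-methoxyphenyl)but-2-ene-1,4-diol | COc1ccc([C@@H](O)/C=C/[C@H](O)c2ccc(OCc3ccccc3)cc2)cc1 | intermediate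
7 | (1S,4S,E)-1-[4-(benzyloxy)phenyl]-1,4-bis(tert-butyldimethylsilyloxy)-4-(4-methoxyphenyl)but-2-ene | COc1ccc([C@@H](O[Si](C)(C)C(C)(C)C)/C=C/[C@H](O[Si](C)(C)C(C)(C)C)c2ccc(OCc3ccccc3)cc2)cc1 | intermediate
8 | carbon monoxide | [C-]#[O+] | starting material
9 | methanol | CO | starting material
10 | dimethyl (2S,3S)-2-[(S)-[4-(benzyloxy)phenyl](tert-butyldimethylsilyloxy)methyl]-3-[(S)-(tert-butyldimethylsilyloxy)(4-methoxyphenyl)methyl]butanedioate | COc1ccc([C@@H](O[Si](C)(C)C(C)(C)C)[C@@H](C(=O)OC)[C@H](C(=O)OC)[C@H](O[Si](C)(C)C(C)(C)C)c2ccc(OCc3ccccc3)cc2)cc1 | intermediate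
11 | dimethyl (2S,3S)-2-[(S)-[4-(benzyloxy)phenyl](hydroxy)methyl]-3-[(S)-hydroxy(4-methoxyphenyl)methyl]butanedioate | COc1ccc([C@@H](O)[C@@H](C(=O)OC)[C@H](C(=O)OC)[C@H](O)c2ccc(OCc3ccccc3)cc2)cc1 | intermediate
12 | (3S,3aS,6S,6aS)-6-[4-(benzyloxy)phenyl]-3-(4-methoxyphenyl)tetrahydro-1H,4H-furo[3,4-c]furan-1,4-dione (cis-fused, both aryl groups exo) | COc1ccc(cc1)[C@H]2OC(=O)[C@H]3[C@@H]2C(=O)O[C@@H]3c4ccc(OCc5ccccc5)cc4 | intermediate
13 | 5-fluorobenzene-1,3-diol | Oc1cc(O)cc(F)c1 | starting material
14 | 1,3-bis(benzyloxy)-5-fluorobenzene | Fc1cc(OCc2ccccc2)cc(OCc2ccccc2)c1 | intermediate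
15 | 1,5-bis(benzyloxy)-2-bromo-3-fluorobenzene | Fc1cc(OCc2ccccc2)cc(OCc2ccccc2)c1Br | intermediate
16 | [2,4-bis(benzyloxy)-6-fluorophenyl]lithium | [Li]c1c(F)cc(OCc2ccccc2)cc1OCc1ccccc1 | intermediate
17 | (2S,3S)-1,4-bis[2,4-bis(benzyloxy)-6-fluorophenyl]-2-[(S)-[4-(benzyloxy)phenyl](hydroxy)methyl]-3-[(S)-hydroxy(4-methoxyphenyl)methyl]butane-1,4-dione | COc1ccc([C@@H](O)[C@@H](C(=O)c2c(F)cc(OCc3ccccc3)cc2OCc2ccccc2)[C@H](C(=O)c2c(F)cc(OCc3ccccc3)cc2OCc2ccccc2)[C@H](O)c2ccc(OCc3ccccc3)cc2)cc1 | intermediate
18 | (2S,2'S,3S,3'S)-5,5',7,7'-tetrakis(benzyloxy)-2-[4-(benzyloxy)phenyl]-2'-(4-methoxyphenyl)-[3,3'-bichromane]-4,4'-dione | COc1ccc([C@H]2Oc3cc(OCc4ccccc4)cc(OCc4ccccc4)c3C(=O)[C@H]2[C@@H]2C(=O)c3c(OCc4ccccc4)cc(OCc4ccccc4)cc3O[C@@H]2c2ccc(OCc3ccccc3)cc2)cc1 | intermediate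
19 | sikokianin A, (2S,2'S,3S,3'S)-5,5',7,7'-tetrahydroxy-2-(4-hydroxyphenyl)-2'-(4-methoxyphenyl)-[3,3'-bichromane]-4,4'-dione | COc1ccc([C@H]2Oc3cc(O)cc(O)c3C(=O)[C@H]2[C@@H]2C(=O)c3c(O)cc(O)cc3O[C@@H]2c2ccc(O)cc2)cc1 | target

**Step count**

Total: 11 steps. Longest linear sequence: 9 steps (steps 1–6 and 9–11); steps 7–8 are a two-step side branch.

**Steps most likely to fail**

Step 5. The palladium acyl may insert only slowly into an alkene flanked by two branched silyloxy(aryl)methyl groups. That leaves time for β-hydride elimination from the alkylpalladium, or for acid-promoted methanolysis of the benzylic silyl ethers. The facial bias may also be incomplete; a wrong-face isomer would show up after step 6 as the endo,endo-diaryl bislactone and could be removed there. Fallback (thermal cycloaddition and ring cleavage in place of metal insertion; sets out from 7, returns at 10): dichloroketene, made from trichloroacetyl chloride and Zn–Cu couple in Et2O, should add suprafacially across the alkene, which again gives the like C3/C3'' relationship. It would give the trans-2,2-dichlorocyclobutanone with the carbonyl on the anisyl-side ring carbon F1 and its regioisomer with the carbonyl on the other ring carbon F2. Ring opening of both with aqueous LiOH (cleavage of the C(=O)–CCl2 bond), silver-assisted hydrolysis of the CHCl2 group (AgNO3, aqueous acetone) and Pinnick oxidation (NaClO2, NaH2PO4, 2-methyl-2-butene), run in sequence without purification, should converge on the bis-silylated succinic acid F3. TMSCHN2 in MeOH/PhMe then gives 10.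

Step 10. The β-alkoxy ketone may undergo retro-aldol cleavage, E1cB dehydration or C3 epimerisation faster than SNAr, because the activating carbonyl is weakened by its ortho and para alkoxy donors. Fallback (aryl ether made first, ketone ring bond last, no base after the ketone exists; sets out from 6, returns at 18): copper-catalysed O-arylation of both hydroxyls of 6 with 1,3-bis(benzyloxy)-5-iodobenzene F4 (from 5-iodobenzene-1,3-diol, BnBr, K2CO3) using CuI, 3,4,7,8-tetramethyl-1,10-phenanthroline and Cs2CO3 in PhMe at 80 °C should give the bis(aryl ether) F5 without touching the carbinol C–O bonds. The conditions of step 5 applied to F5 would give the bis(aryloxy) diester F6. Me3SnOH in 1,2-dichloroethane at 80 °C would give the diacid F7. Conversion to the bis(acid chloride) with 1-chloro-N,N,2-trimethylprop-1-en-1-amine and SnCl4 at −78 °C should then close both pyranone rings by Friedel–Crafts acylation ortho to each ether oxygen (C4–C4a, C4''–C4a''), giving 18.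

Step 3. The catalyst may discriminate poorly between the aryl and the alkenyl flank of each ketone, and borane may add in a conjugate sense to the electron-poor alkene. Fallback (kinetic resolution in place of asymmetric reduction; sets out from 5, returns at 6): Luche reduction (NaBH4, CeCl3·7H2O, MeOH, −78 °C) should give the stereoisomer mixture of the enediol F8. Sharpless kinetic resolution (Ti(OiPr)4, L-(+)-diisopropyl tartrate, t-BuOOH, 4 Å sieves, CH2Cl2, −20 °C) should epoxidise every diol that contains an (R) carbinol and leave (S,S)-diol 6 to be recovered.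

**Further compounds**

F1 | step 5 | trans-2,2-dichlorocyclobutanone from 7, carbonyl on the ring carbon that bears the (S)-(4-methoxyphenyl)(silyloxy)methyl arm | COc1ccc([C@@H](O[Si](C)(C)C(C)(C)C)[C@H]2C(=O)C(Cl)(Cl)[C@@H]2[C@H](O[Si](C)(C)C(C)(C)C)c2ccc(OCc3ccccc3)cc2)cc1
F2 | step 5 | regioisomeric trans-2,2-dichlorocyclobutanone, carbonyl on the ring carbon that bears the (S)-(4-benzyloxyphenyl)(silyloxy)methyl arm | COc1ccc([C@@H](O[Si](C)(C)C(C)(C)C)[C@H]2C(Cl)(Cl)C(=O)[C@@H]2[C@H](O[Si](C)(C)C(C)(C)C)c2ccc(OCc3ccccc3)cc2)cc1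
F3 | step 5 | (2S,3S)-2-[(S)-[4-(benzyloxy)phenyl](tert-butyldimethylsilyloxy)methyl]-3-[(S)-(tert-butyldimethylsilyloxy)(4-methoxyphenyl)methyl]butanedioic acid | COc1ccc([C@@H](O[Si](C)(C)C(C)(C)C)[C@@H](C(=O)O)[C@H](C(=O)O)[C@H](O[Si](C)(C)C(C)(C)C)c2ccc(OCc3ccccc3)cc2)cc1
F4 | step 10 | 1,3-bis(benzyloxy)-5-iodobenzene | Ic1cc(OCc2ccccc2)cc(OCc2ccccc2)c1
F5 | step 10 | (1S,4S,E)-1-[4-(benzyloxy)phenyl]-1,4-bis[3,5-bis(benzyloxy)phenoxy]-4-(4-methoxyphenyl)but-2-ene | COc1ccc([C@@H](Oc2cc(OCc3ccccc3)cc(OCc3ccccc3)c2)/C=C/[C@H](Oc2cc(OCc3ccccc3)cc(OCc3ccccc3)c2)c2ccc(OCc3ccccc3)cc2)cc1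
F6 | step 10 | dimethyl (2S,3S)-2-[(S)-[4-(benzyloxy)phenyl][3,5-bis(benzyloxy)phenoxy]methyl]-3-[(S)-[3,5-bis(benzyloxy)phenoxy](4-methoxyphenyl)methyl]butanedioate | COc1ccc([C@@H](Oc2cc(OCc3ccccc3)cc(OCc3ccccc3)c2)[C@@H](C(=O)OC)[C@H](C(=O)OC)[C@H](Oc2cc(OCc3ccccc3)cc(OCc3ccccc3)c2)c2ccc(OCc3ccccc3)cc2)cc1
F7 | step 10 | (2S,3S)-2-[(S)-[4-(benzyloxy)phenyl][3,5-bis(benzyloxy)phenoxy]methyl]-3-[(S)-[3,5-bis(benzyloxy)phenoxy](4-methoxyphenyl)methyl]butanedioic acid | COc1ccc([C@@H](Oc2cc(OCc3ccccc3)cc(OCc3ccccc3)c2)[C@@H](C(=O)O)[C@H](C(=O)O)[C@H](Oc2cc(OCc3ccccc3)cc(OCc3ccccc3)c2)c2ccc(OCc3ccccc3)cc2)cc1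
F8 | step 3 | (E)-1-[4-(benzyloxy)phenyl]-4-(4-methoxyphenyl)but-2-ene-1,4-diol, mixture of carbinol stereoisomers | COc1ccc(C(O)/C=C/C(O)c2ccc(OCc3ccccc3)cc2)cc1
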